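## Retrosynthetic overview

1. Locants: C1 (CO2H), C2, dioxane carbons C3–C6 (O2 on C3, O1 on C6), side chain C1'–C8'. The strategy rests on C3 and C6 being the 1,4-related peroxide carbons of the 1,2-dioxane ring while C6 carries C1'–C2'–C3': a temporary C3–C3' bond turns C3–C6 plus C1'–C3' into a cyclohepta-1,3-diene whose 1,4-endoperoxide is the dioxane.
2. Late disconnections: C3'=C4' (Julia–Kocienski, 26 + 33); C2–C3 (silyl ketene acetal on the peroxycarbenium ion from bridged lactone 20); C3–C3' (Baeyer–Villiger of ketone 19); C4–H (diimide on 16).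
3. Key disconnection: C6–O1 and C3–O2 by [4+2] addition of singlet oxygen to the silyl ether 14 of cis-3,5,7-trimethylcyclohepta-2,4-dien-1-ol.
4. 14 comes from ring-closing metathesis of triene 13. Its ring-cis C3=C4 bond comes from propynyl addition, trans-hydroalumination/iodination and vinyl Stille coupling; C3' from transfer hydrogenation, C2' from Evans alkylation, C6' from organocatalytic vinylation.
5. Ring order: cycloheptadiene (step 8), then the 1,2-dioxane inside a 6,7-dioxabicyclo[3.2.2]nonene (step 9), then the carbocycle is expanded to a lactone (step 13) and opened (step 14).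

Key step: step 9

Assumption: the iminium-catalysed vinylation of step 17 is taken to follow the usual facial preference of 5-benzyl-2-tert-butylimidazolidinones (the (2S,5S) catalyst leaves the Re face of C3 of the enal iminium ion open), so the (2R,5R) catalyst is specified for the (S) centre; if the sense proves opposite, the enantiomeric catalyst is used with no other change.

## Route

Step 1
Reactants: 1 (S)-4-benzyl-3-propionyloxazolidin-2-one; 2 3-bromo-2-methylprop-1-ene
Product: 4 (S)-4-benzyl-3-[(R)-2,4-dimethylpent-4-enoyl]oxazolidin-2-one, via sodium enolate 3 (not isolated)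
Conditions: NaN(SiMe3)2, THF, −78 °C; then 2, −78 → −40 °C
Reagents that add atoms: none
Why: Evans asymmetric alkylation, in which the chelated sodium (Z)-enolate is alkylated by the allylic bromide on the face away from the benzyl group, setting C2' as R.

Step 2
Reactants: 4 (S)-4-benzyl-3-[(R)-2,4-dimethylpent-4-enoyl]oxazolidin-2-one
Product: 5 (R)-N-methoxy-N,2,4-trimethylpent-4-enamide
Conditions: MeNH(OMe)·HCl, AlMe3, CH2Cl2, −10 → 25 °C
Reagents that add atoms: N,O-dimethylhydroxylamine hydrochloride, CNOC.Cl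
Why: Aluminium amide transamination of the N-acyloxazolidinone (Weinreb amide formation) should cleave the exocyclic acyl group without touching the α-stereocentre and return the auxiliary.

Step 3
Reactants: 5 (R)-N-methoxy-N,2,4-trimethylpent-4-enamide; 6 prop-1-yn-1-ylmagnesium bromide
Product: 7 (R)-5,7-dimethyloct-7-en-2-yn-4-one
Conditions: THF, −20 → 0 °C; cold aq NH4Cl
Reagents that add atoms: none
Why: Weinreb ketone synthesis, in which the magnesium chelate of the tetrahedral adduct survives until the cold quench, so the alkynyl Grignard reagent adds once and the epimerisable C2' centre is spared.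

Step 4
Reactants: 7 (R)-5,7-dimethyloct-7-en-2-yn-4-one
Product: 8 (4R,5R)-5,7-dimethyloct-7-en-2-yn-4-ol
Conditions: Ru[(R,R)-TsNCHPhCHPhNH](p-cymene) (2 mol%, preformed from RuCl[(R,R)-TsDPEN](p-cymene) and KOH), i-PrOH, 25 °C
Reagents that add atoms: none
Why: Noyori asymmetric transfer hydrogenation of the ynone under control of the (R,R)-diamine ligand should give the (4R) propargylic alcohol (the later C3' carbinol) in a neutral medium that reduces neither alkene nor alkyne and does not epimerise C2'.

Step 5
Reactants: 8 (4R,5R)-5,7-dimethyloct-7-en-2-yn-4-ol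
Product: 10 (2Z,4R,5R)-2-iodo-5,7-dimethylocta-2,7-dien-4-ol, via alkenylaluminate 9 (not isolated)
Conditions: NaAlH2(OCH2CH2OMe)2, THF, 0 → 25 °C; EtOAc; then I2 (1.2 equiv), −78 °C; cold aq Na2S2O3
Reagents that add atoms: iodine, II
Why: Hydroxyl-directed trans-hydroalumination of the propargylic alcohol places aluminium on the distal alkyne carbon cis to the carbinol carbon within a five-membered alkoxyaluminate, and iodinolysis with retention gives the (Z)-iodide that the ring-cis C3=C4 bond demands (a syn-carbometalated dienyl reagent would have the opposite geometry); iodine is kept near stoichiometric and cold so that the methallyl alkene is not iodoetherified.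

Step 6
Reactants: 10 (2Z,4R,5R)-2-iodo-5,7-dimethylocta-2,7-dien-4-ol; 11 tributyl(vinyl)stannane
Product: 12 (3Z,5R,6R)-3,6,8-trimethylnona-1,3,8-trien-5-ol
Conditions: PdCl2(MeCN)2 (5 mol%), DMF, 25 °C
Reagents that add atoms: none
Why: Stille cross-coupling transfers the vinyl group (C5) with retention of the (Z) alkenyl iodide geometry under neutral conditions that tolerate the free allylic alcohol.

Step 7
Reactants: 12 (3Z,5R,6R)-3,6,8-trimethylnona-1,3,8-trien-5-ol
Product: 13 tert-butyl(dimethyl){[(3Z,5R,6R)-3,6,8-trimethylnona-1,3,8-trien-5-yl]oxy}silane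
Conditions: TBSOTf, 2,6-lutidine, CH2Cl2, −78 → 0 °C
Reagents that add atoms: tert-butyldimethylsilyl trifluoromethanesulfonate, CC(C)(C)[Si](C)(C)OS(=O)(=O)C(F)(F)F
Why: Silyl ether formation with the silyl triflate caps the hindered secondary allylic alcohol with the bulky group that later steers oxygen to the opposite face.

Step 8
Reactants: 13 tert-butyl(dimethyl){[(3Z,5R,6R)-3,6,8-trimethylnona-1,3,8-trien-5-yl]oxy}silane
Product: 14 tert-butyl(dimethyl){[(1R,7R)-3,5,7-trimethylcyclohepta-2,4-dien-1-yl]oxy}silane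
Conditions: RuCl2(=CHPh)(PCy3)(H2IMes) (5 mol%), CH2Cl2 (0.005 M), 40 °C
Reagents that add atoms: none
Why: Ring-closing alkene metathesis, in which the catalyst loads on the monosubstituted vinyl terminus and closes onto the 1,1-disubstituted methallyl alkene to form the trisubstituted C5=C6 bond of the seven-membered ring with loss of ethene, the preset (Z) alkene supplying the second ring double bond.

Step 9
Reactants: 14 tert-butyl(dimethyl){[(1R,7R)-3,5,7-trimethylcyclohepta-2,4-dien-1-yl]oxy}silane; 15 dioxygen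
Product: 16 tert-butyl(dimethyl){[(1R,2R,3R,5R)-3,5,8-trimethyl-6,7-dioxabicyclo[3.2.2]non-8-en-2-yl]oxy}silane (silyloxy and 3-methyl turned toward the C8=C9 bridge)
Conditions: O2, 5,10,15,20-tetraphenylporphyrin (1 mol%), CH2Cl2, −78 °C, visible light; kept cold and used at once
Reagents that add atoms: none
Why: Singlet oxygen, formed by energy transfer from the excited porphyrin, adds as the 2π partner across C3 and C6 of the ring-enforced s-cis diene in a concerted suprafacial [4+2] cycloaddition that forms C6–O1 and C3–O2 and leaves the C4=C5 double bond. The closest known reaction type is the photo-oxygenation of cyclohexa-1,3-dienes and cyclohepta-1,3-dienes to bridged bicyclic endoperoxides. The 1,2-dioxane ring (O1, O2, C3, C4, C5, C6) is closed by cycloaddition, both ring bonds being made in the same event, so the product is a 6,7-dioxabicyclo[3.2.2]non-8-ene. The new stereocentres C6 and C3 are set together by the face of attack, which is controlled by the allylic silyloxy group on C3' and the cis C2' methyl: oxygen should add anti to both, which gives the C6 configuration of the target relative to C2'. The step needs cycloaddition to outrun the ene reaction at the allylic methyl and methylene hydrogens and needs a single diene face; the first is secured by the cyclic s-cis diene and the low temperature, the second by the bulky silyl ether next to the diene terminus.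

Step 10
Reactants: 16 tert-butyl(dimethyl){[(1R,2R,3R,5R)-3,5,8-trimethyl-6,7-dioxabicyclo[3.2.2]non-8-en-2-yl]oxy}silane
Product: 17 tert-butyl(dimethyl){[(1R,2R,3R,5S,8S)-3,5,8-trimethyl-6,7-dioxabicyclo[3.2.2]nonan-2-yl]oxy}silane
Conditions: KO2CN=NCO2K (excess, in portions), AcOH, MeOH/CH2Cl2, −20 → 5 °C
Reagents that add atoms: none
Why: Diimide reduction (concerted syn transfer of two hydrogens) saturates C4=C5 without cleaving the O–O bond, and the reagent should approach from the peroxide-bridge face because the other face is covered by the C2' methyl and the silyloxy group of the three-carbon bridge, so the C4 methyl ends up syn to that bridge (4S of the target).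

Step 11
Reactants: 17 tert-butyl(dimethyl){[(1R,2R,3R,5S,8S)-3,5,8-trimethyl-6,7-dioxabicyclo[3.2.2]nonan-2-yl]oxy}silane
Product: 18 (1R,2R,3R,5R,8S)-3,5,8-trimethyl-6,7-dioxabicyclo[3.2.2]nonan-2-ol
Conditions: HF (48% aq), MeCN, 0 → 25 °C
Reagents that add atoms: none
Why: Acidic fluoride desilylation frees the C3' alcohol, basic fluoride being avoided because a β-peroxy alkoxide can fragment with loss of the O–O bond.

Step 12
Reactants: 18 (1R,2R,3R,5R,8S)-3,5,8-trimethyl-6,7-dioxabicyclo[3.2.2]nonan-2-ol
Product: 19 (1R,3R,5S,8S)-3,5,8-trimethyl-6,7-dioxabicyclo[3.2.2]nonan-2-one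
Conditions: Dess–Martin periodinane, CH2Cl2, 0 → 25 °C; neutral aq Na2S2O3 wash; used at once
Reagents that add atoms: none
Why: Dess–Martin oxidation without added base gives the α-peroxy ketone while avoiding Kornblum–DeLaMare cleavage through the now acidic C3–H and enolisation at C2'.

Step 13
Reactants: 19 (1R,3R,5S,8S)-3,5,8-trimethyl-6,7-dioxabicyclo[3.2.2]nonan-2-one
Product: 20 (1R,4R,6S,9S)-4,6,9-trimethyl-2,7,8-trioxabicyclo[4.2.2]decan-3-one
Conditions: mCPBA, CH2Cl2, 0 → 25 °C
Reagents that add atoms: 3-chloroperoxybenzoic acid, OOC(=O)c1cccc(Cl)c1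
Why: Proposed new method: Baeyer–Villiger oxidation of an α-peroxy ketone is meant to insert oxygen into the C3–C3' bond, the peracid adding to the bridged ketone and the bridgehead C3 then migrating with retention in the Criegee adduct in preference to the secondary C2', because a lone pair of the attached peroxide oxygen stabilises the positive charge that builds up on the migrating carbon (the same stabilisation that makes peroxycarbenium ions accessible), which gives the acyloxy peroxyacetal; the closest known reaction type is the Baeyer–Villiger oxidation of α-alkoxy ketones such as 7-oxabicyclo[2.2.1]heptan-2-ones, in which the oxygen-bearing bridgehead carbon migrates.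

Step 14
Reactants: 20 (1R,4R,6S,9S)-4,6,9-trimethyl-2,7,8-trioxabicyclo[4.2.2]decan-3-one; 21 tert-butyl[(1-methoxyethenyl)oxy]dimethylsilane
Product: 23 (2R)-3-[(3S,5S,6S)-6-(2-methoxy-2-oxoethyl)-3,5-dimethyl-1,2-dioxan-3-yl]-2-methylpropanoic acid, via trimethylsilyl ester 22 (not isolated)
Conditions: TMSOTf (1.2 equiv), CH2Cl2, −78 → −40 °C; aq pH 5 buffer
Reagents that add atoms: none
Why: Lewis acid-mediated substitution of a peroxyacetal by a silyl ketene acetal (Mukaiyama-type addition to a peroxycarbenium ion), in which silylation of the lactone carbonyl ionises the C3–O bond and axial attack on the half-chair cation that holds the C4 methyl and the C6 CH2 chain pseudoequatorial (C6 methyl pseudoaxial) through a chair-like transition state should place the acetate cis to both, setting C3 as in the target.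

Step 15
Reactants: 23 (2R)-3-[(3S,5S,6S)-6-(2-methoxy-2-oxoethyl)-3,5-dimethyl-1,2-dioxan-3-yl]-2-methylpropanoic acid
Product: 25 methyl 2-[(3S,4S,6R)-6-[(2R)-3-hydroxy-2-methylpropyl]-4,6-dimethyl-1,2-dioxan-3-yl]acetate, via mixed anhydride 24 (not isolated)
Conditions: i-BuOCOCl, N-methylmorpholine, THF, −15 °C; then NaBH4, THF/H2O, −15 → 0 °C
Reagents that add atoms: none
Why: Mixed carbonic anhydride activation followed by borohydride reduction converts the C3' acid into the primary alcohol chemoselectively, NaBH4 leaving the methyl ester and the dialkyl peroxide untouched and C2' unepimerised.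

Step 16
Reactants: 25 methyl 2-[(3S,4S,6R)-6-[(2R)-3-hydroxy-2-methylpropyl]-4,6-dimethyl-1,2-dioxan-3-yl]acetate
Product: 26 methyl 2-[(3S,4S,6S)-4,6-dimethyl-6-[(2R)-2-methyl-3-oxopropyl]-1,2-dioxan-3-yl]acetate
Conditions: Dess–Martin periodinane, NaHCO3, CH2Cl2, 0 → 25 °C
Reagents that add atoms: none
Why: Dess–Martin oxidation gives the α-branched C3' aldehyde without over-oxidation or epimerisation at C2' and is compatible with the peroxide.

Step 17
Reactants: 27 (E)-but-2-enal; 28 potassium (E)-styryltrifluoroborate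
Product: 30 (3S,4E)-3-methyl-5-phenylpent-4-en-1-ol, via aldehyde 29 (not isolated)
Conditions: (2R,5R)-5-benzyl-2-tert-butyl-3-methylimidazolidin-4-one·HCl (20 mol%), HF (48% aq, 1 equiv), DME, −20 °C; then NaBH4, EtOH, 0 °C
Reagents that add atoms: none
Why: Iminium-catalysed enantioselective conjugate addition of an alkenyl trifluoroborate to an enal (organocatalytic vinylation) delivers the styryl group, with its (E) geometry kept, to the open face of the iminium ion and so sets C6' as S, and borohydride reduction in the same flask gives the alcohol.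

Step 18
Reactants: 30 (3S,4E)-3-methyl-5-phenylpent-4-en-1-ol; 31 1-phenyl-1H-tetrazole-5-thiol
Product: 32 5-{[(3S,4E)-3-methyl-5-phenylpent-4-en-1-yl]sulfanyl}-1-phenyl-1H-tetrazole
Conditions: PPh3, DIAD, THF, 0 → 25 °C
Reagents that add atoms: none
Why: Mitsunobu thioetherification of the primary alcohol with the acidic tetrazole thiol.

Step 19
Reactants: 32 5-{[(3S,4E)-3-methyl-5-phenylpent-4-en-1-yl]sulfanyl}-1-phenyl-1H-tetrazole
Product: 33 5-{[(3S,4E)-3-methyl-5-phenylpent-4-en-1-yl]sulfonyl}-1-phenyl-1H-tetrazole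
Conditions: H2O2 (30% aq), (NH4)6Mo7O24·4H2O (10 mol%), EtOH, 0 → 25 °C
Reagents that add atoms: hydrogen peroxide, OO
Why: Molybdate-catalysed sulfide-to-sulfone oxidation, chosen because it should not epoxidise the styrene.

Step 20
Reactants: 33 5-{[(3S,4E)-3-methyl-5-phenylpent-4-en-1-yl]sulfonyl}-1-phenyl-1H-tetrazole; 26 methyl 2-[(3S,4S,6S)-4,6-dimethyl-6-[(2R)-2-methyl-3-oxopropyl]-1,2-dioxan-3-yl]acetate
Product: 35 methyl 2-[(3S,4S,6R)-6-[(2R,3E,6S,7E)-2,6-dimethyl-8-phenylocta-3,7-dien-1-yl]-4,6-dimethyl-1,2-dioxan-3-yl]acetate, via sulfonyl carbanion 34 (not isolated)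
Conditions: KN(SiMe3)2, DME, −60 °C; then 26, −60 → 25 °C
Reagents that add atoms: none
Why: Julia–Kocienski olefination, in which addition of the metalated phenyltetrazolyl sulfone to the α-branched aldehyde, Smiles rearrangement and anti elimination give the (E)-C3'=C4' alkene in one pot without a reductive step that the peroxide would not survive.

Step 21
Reactants: 35 methyl 2-[(3S,4S,6R)-6-[(2R,3E,6S,7E)-2,6-dimethyl-8-phenylocta-3,7-dien-1-yl]-4,6-dimethyl-1,2-dioxan-3-yl]acetate
Product: 37 2-[(3S,4S,6R)-6-[(2R,3E,6S,7E)-2,6-dimethyl-8-phenylocta-3,7-dien-1-yl]-4,6-dimethyl-1,2-dioxan-3-yl]acetic acid, via lithium carboxylate 36 (not isolated)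
Conditions: LiOH, THF/MeOH/H2O, 0 → 25 °C; then 1 M HCl to pH 3
Reagents that add atoms: lithium hydroxide, [Li+].[OH-]
Why: Ester saponification at low temperature followed by mild acidification gives the acid, the dialkyl peroxide and both alkenes being stable to these conditions.

## Compound list

1 | (S)-4-benzyl-3-propionyloxazolidin-2-one | CCC(=O)N1[C@@H](Cc2ccccc2)COC1=O | starting material
2 | 3-bromo-2-methylprop-1-ene | CC(=C)CBr | starting material
3 | sodium (Z)-enolate of 1 | C/C=C(\[O-])N1[C@@H](Cc2ccccc2)COC1=O.[Na+] | intermediate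
4 | (S)-4-benzyl-3-[(R)-2,4-dimethylpent-4-enoyl]oxazolidin-2-one | C=C(C)C[C@@H](C)C(=O)N1[C@@H](Cc2ccccc2)COC1=O | intermediate
5 | (R)-N-methoxy-N,2,4-trimethylpent-4-enamide | C=C(C)C[C@@H](C)C(=O)N(C)OC | intermediate
6 | prop-1-yn-1-ylmagnesium bromide | CC#C[Mg]Br | starting material
7 | (R)-5,7-dimethyloct-7-en-2-yn-4-one | CC#CC(=O)[C@H](C)CC(C)=C | intermediate
8 | (4R,5R)-5,7-dimethyloct-7-en-2-yn-4-ol | CC#C[C@H](O)[C@H](C)CC(C)=C | intermediate
9 | sodium cyclic alkenyl(alkoxy)bis(2-methoxyethoxy)aluminate of 8 (aluminium on C2, cis to C4) | C/C1=C/[C@@H]([C@H](C)CC(C)=C)O[Al-]1(OCCOC)OCCOC.[Na+] | intermediate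
10 | (2Z,4R,5R)-2-iodo-5,7-dimethylocta-2,7-dien-4-ol | C/C(I)=C/[C@H](O)[C@H](C)CC(C)=C | intermediate
11 | tributyl(vinyl)stannane | C=C[Sn](CCCC)(CCCC)CCCC | starting material
12 | (3Z,5R,6R)-3,6,8-trimethylnona-1,3,8-trien-5-ol | C=C/C(C)=C\[C@H](O)[C@H](C)CC(C)=C | intermediate
13 | tert-butyl(dimethyl){[(3Z,5R,6R)-3,6,8-trimethylnona-1,3,8-trien-5-yl]oxy}silane | C=C/C(C)=C\[C@H](O[Si](C)(C)C(C)(C)C)[C@H](C)CC(C)=C | intermediate
14 | tert-butyl(dimethyl){[(1R,7R)-3,5,7-trimethylcyclohepta-2,4-dien-1-yl]oxy}silane (cis) | C[C@@H]1CC(C)=CC(C)=C[C@@H]1O[Si](C)(C)C(C)(C)C | intermediate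
15 | dioxygen | O=O | starting material
16 | tert-butyl(dimethyl){[(1R,2R,3R,5R)-3,5,8-trimethyl-6,7-dioxabicyclo[3.2.2]non-8-en-2-yl]oxy}silane | C[C@@H]1C[C@]2(C)C=C(C)[C@@H](OO2)[C@@H]1O[Si](C)(C)C(C)(C)C | intermediate
17 | tert-butyl(dimethyl){[(1R,2R,3R,5S,8S)-3,5,8-trimethyl-6,7-dioxabicyclo[3.2.2]nonan-2-yl]oxy}silane | C[C@@H]1C[C@]2(C)C[C@H](C)[C@@H](OO2)[C@@H]1O[Si](C)(C)C(C)(C)C | intermediate
18 | (1R,2R,3R,5R,8S)-3,5,8-trimethyl-6,7-dioxabicyclo[3.2.2]nonan-2-ol | C[C@@H]1C[C@]2(C)C[C@H](C)[C@@H](OO2)[C@@H]1O | intermediate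
19 | (1R,3R,5S,8S)-3,5,8-trimethyl-6,7-dioxabicyclo[3.2.2]nonan-2-one | C[C@@H]1C[C@]2(C)C[C@H](C)[C@@H](OO2)C1=O | intermediate
20 | (1R,4R,6S,9S)-4,6,9-trimethyl-2,7,8-trioxabicyclo[4.2.2]decan-3-one | C[C@@H]1C[C@]2(C)C[C@H](C)[C@@H](OO2)OC1=O | intermediate
21 | tert-butyl[(1-methoxyethenyl)oxy]dimethylsilane | C=C(OC)O[Si](C)(C)C(C)(C)C | starting material
22 | trimethylsilyl ester of 23 | C[Si](C)(C)OC(=O)[C@H](C)C[C@]1(C)C[C@H](C)[C@H](CC(=O)OC)OO1 | intermediate
23 | (2R)-3-[(3S,5S,6S)-6-(2-methoxy-2-oxoethyl)-3,5-dimethyl-1,2-dioxan-3-yl]-2-methylpropanoic acid | OC(=O)[C@H](C)C[C@]1(C)C[C@H](C)[C@H](CC(=O)OC)OO1 | intermediate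
24 | isobutyl carbonic mixed anhydride of 23 | CC(C)COC(=O)OC(=O)[C@H](C)C[C@]1(C)C[C@H](C)[C@H](CC(=O)OC)OO1 | intermediate
25 | methyl 2-[(3S,4S,6R)-6-[(2R)-3-hydroxy-2-methylpropyl]-4,6-dimethyl-1,2-dioxan-3-yl]acetate | OC[C@H](C)C[C@]1(C)C[C@H](C)[C@H](CC(=O)OC)OO1 | intermediate
26 | methyl 2-[(3S,4S,6S)-4,6-dimethyl-6-[(2R)-2-methyl-3-oxopropyl]-1,2-dioxan-3-yl]acetate | O=C[C@H](C)C[C@]1(C)C[C@H](C)[C@H](CC(=O)OC)OO1 | intermediate
27 | (E)-but-2-enal | C/C=C/C=O | starting material
28 | potassium (E)-styryltrifluoroborate | [K+].F[B-](F)(F)/C=C/c1ccccc1 | starting material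
29 | (3S,4E)-3-methyl-5-phenylpent-4-enal | C[C@H](/C=C/c1ccccc1)CC=O | intermediate
30 | (3S,4E)-3-methyl-5-phenylpent-4-en-1-ol | C[C@H](/C=C/c1ccccc1)CCO | intermediate
31 | 1-phenyl-1H-tetrazole-5-thiol | Sc1nnnn1-c1ccccc1 | starting material
32 | 5-{[(3S,4E)-3-methyl-5-phenylpent-4-en-1-yl]sulfanyl}-1-phenyl-1H-tetrazole | C[C@H](/C=C/c1ccccc1)CCSc1nnnn1-c1ccccc1 | intermediate
33 | 5-{[(3S,4E)-3-methyl-5-phenylpent-4-en-1-yl]sulfonyl}-1-phenyl-1H-tetrazole | C[C@H](/C=C/c1ccccc1)CCS(=O)(=O)c1nnnn1-c1ccccc1 | intermediate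
34 | potassium α-sulfonyl carbanion of 33 | C[C@H](/C=C/c1ccccc1)C[CH-]S(=O)(=O)c1nnnn1-c1ccccc1.[K+] | intermediate
35 | methyl 2-[(3S,4S,6R)-6-[(2R,3E,6S,7E)-2,6-dimethyl-8-phenylocta-3,7-dien-1-yl]-4,6-dimethyl-1,2-dioxan-3-yl]acetate | C[C@H](/C=C/c1ccccc1)C/C=C/[C@H](C)C[C@]1(C)C[C@H](C)[C@H](CC(=O)OC)OO1 | intermediate
36 | lithium carboxylate of 37 | C[C@H](/C=C/c1ccccc1)C/C=C/[C@H](C)C[C@]1(C)C[C@H](C)[C@H](CC(=O)[O-])OO1.[Li+] | intermediate
37 | 2-[(3S,4S,6R)-6-[(2R,3E,6S,7E)-2,6-dimethyl-8-phenylocta-3,7-dien-1-yl]-4,6-dimethyl-1,2-dioxan-3-yl]acetic acid (CNP0179089.2) | C[C@H](/C=C/c1ccccc1)C/C=C/[C@H](C)C[C@]1(C)C[C@H](C)[C@H](CC(=O)O)OO1 | target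

## Step count

Total steps: 21. Longest linear sequence: 18 (steps 1–16, 20, 21); the sulfone branch is steps 17–19.

## Steps most likely to fail

**Step 13 (bears the label).** What may go wrong: migration of C2' instead of the peroxide-bearing C3 in the Criegee adduct, or acid- or base-triggered cleavage of the α-peroxy ketone before oxygen is inserted. The fallback cuts the same C3–C3' bond by Beckmann fragmentation, in which no second migrating group competes. It sets out from 19. Oximation (NH2OH·HCl, NaOAc, MeOH) should give the oxime of 19 F1. Activation with methanesulfonyl chloride and 2,6-lutidine in CH2Cl2 at −20 °C should give the O-methanesulfonyl oxime F2, which is not isolated. With added methanol it should fragment to (2R)-3-[(3R,5S)-6-methoxy-3,5-dimethyl-1,2-dioxan-3-yl]-2-methylpropanenitrile F3, as a mixture at the acetal carbon that does not matter because this carbon is ionised again. Half-reduction of the nitrile (i-Bu2AlH, toluene, −78 °C) should give (2R)-3-[(3R,5S)-6-methoxy-3,5-dimethyl-1,2-dioxan-3-yl]-2-methylpropanal F4. Julia–Kocienski olefination with 33 under the conditions of step 20 should give (3R,5S)-6-methoxy-3,5-dimethyl-3-[(2R,3E,6S,7E)-2,6-dimethyl-8-phenylocta-3,7-dien-1-yl]-1,2-dioxane F5. Substitution of the methoxy group with 21 and TMSOTf (CH2Cl2, −78 °C), as in step 14, returns to the route at 35. The reaction types used are known ones: Beckmann fragmentation of ketoximes with an α-oxygen substituent, nitrile half-reduction, Julia–Kocienski olefination and ketene acetal substitution of 3-alkoxy-1,2-dioxanes.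

**Step 9.** What may go wrong: ene hydroperoxidation at the allylic methyl and methylene hydrogens competing with cycloaddition, or insufficient discrimination between the two diene faces. The fallback makes the same two C–O bonds with ground-state oxygen through the diene radical cation, a chain oxygenation known for conjugated dienes that has no ene channel: 14, O2, (4-BrC6H4)3N SbCl6 (catalytic), CH2Cl2, −78 °C. It sets out from 14 and returns at 16, attack again being expected anti to the silyloxy group. This fallback makes no new compound, F0.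

**Step 10.** What may go wrong: hydrogen transfer to the hindered trisubstituted alkene being so slow that the unsaturated endoperoxide rearranges before it is reduced, the C4 methyl having to move toward the silyloxy group of the neighbouring bridge. The fallback changes the order of events. It sets out from 16, which is desilylated first (HF, MeCN, 0 °C) to (1R,2R,3R,5R)-3,5,8-trimethyl-6,7-dioxabicyclo[3.2.2]non-8-en-2-ol F6, in which that contact is much smaller. Diimide (KO2CN=NCO2K, AcOH) is then applied to F6 and should give 18, where the route is rejoined. The C2' methyl and the hydroxyl still screen the face toward the three-carbon bridge. A hydroxyl-directed hydrogenation is not used because the hydroxyl sits on the face that must stay unreduced.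

## Further compounds

F1 | step 13 | oxime of ketone 19 | C[C@@H]1C[C@]2(C)C[C@H](C)[C@@H](OO2)C1=NO
F2 | step 13 | O-methanesulfonyl oxime of ketone 19 | C[C@@H]1C[C@]2(C)C[C@H](C)[C@@H](OO2)C1=NOS(C)(=O)=O
F3 | step 13 | (2R)-3-[(3R,5S)-6-methoxy-3,5-dimethyl-1,2-dioxan-3-yl]-2-methylpropanenitrile | N#C[C@H](C)C[C@]1(C)C[C@H](C)C(OC)OO1
F4 | step 13 | (2R)-3-[(3R,5S)-6-methoxy-3,5-dimethyl-1,2-dioxan-3-yl]-2-methylpropanal | O=C[C@H](C)C[C@]1(C)C[C@H](C)C(OC)OO1
F5 | step 13 | (3R,5S)-6-methoxy-3,5-dimethyl-3-[(2R,3E,6S,7E)-2,6-dimethyl-8-phenylocta-3,7-dien-1-yl]-1,2-dioxane | C[C@H](/C=C/c1ccccc1)C/C=C/[C@H](C)C[C@]1(C)C[C@H](C)C(OC)OO1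
F0 | step 9 | none | none
F6 | step 10 | (1R,2R,3R,5R)-3,5,8-trimethyl-6,7-dioxabicyclo[3.2.2]non-8-en-2-ol | C[C@@H]1C[C@]2(C)C=C(C)[C@@H](OO2)[C@@H]1O
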